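Violet, the earlier run, is the one flask I can read a speed from.

| setting | violet | alder | larch | birch |
|---|---|---|---|---|
| electrophile | 0.60 M | 0.40 M | 0.40 M | 0.40 M |
| nucleophile | 0.60 M | 0.600 M | 0.600 M | 0.600 M |
| free base | 0.80 M | 0.800 M | 1.00 M | 1.40 M |
| remark | run made earlier |  |  |  |
| time |  | 2.5 h | 2.5 h | 2.5 h |

violet run (percent of the electrophile charged)

| time / min | electrophile / % | target / % |
|---|---|---|
| 15.0 | 71 | 28 |
| 30.0 | 50 | 37 |
| 50.0 | 41 | 40 |
| 60.0 | 36 | 46 |
| 80.0 | 28 | 51 |
| 90.0 | 30 | 50 |

(each reading ± 1.5 percentage points)

- on the list of suspects stand: electrophile + nucleophile -> acid set free + target; nucleophile + acid set free <-> protonated nucleophile; acid set free + free base <-> salt of the base; nucleophile <-> dormant form; target <-> isomer of the product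
- no earlier run changes the charge of free base; that part of a forecast is a guess

- part of the electrophile that has reacted at the end, alder
- part of the electrophile that has reacted at the end, larch
- part of the electrophile that has reacted at the end, birch
- what raising the concentration of free base from its lowest to its highest value here does to the part of the electrophile that has reacted (changes below 5 percentage points count as none) (no change / it rises / it falls)

Violet was charged with 0.60 M of electrophile and 0.60 M of nucleophile, so for a one-to-one reaction the reciprocal of c(electrophile) should climb in a straight line. I count as nucleophile whatever is charged and not yet spent, and any steady share parked elsewhere sits inside the slope. That rise per minute, averaged over the readings, is my apparent constant, 0.0492 /M/min.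

Alder holds 0.40 M of electrophile against 0.600 M of nucleophile, so the electrophile is the limiting reagent, and the question is how far it gets towards zero in 2.5 h. Take two extremes. If c(nucleophile) stayed at 0.600 M, a pseudo-first-order flask, 98.8% would react. If the nucleophile were matched to the electrophile at 0.40 M, as in violet, 74.7% would react. In my count alder's nucleophile falls but stays 0.200 M above its electrophile, so I place alder between these extremes. The ratio of nucleophile to electrophile then grows by the exponential of constant times excess times time, here a factor 4.38. That leaves 8.99% of the electrophile, so I commit to 91.0% reacted.

Free base is a guess: even the lowest charge, 0.800 M, exceeds the 0.40 M of acid that can be set free, so I give larch and birch the same figure.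

The forecast gives 91% for alder, 91% for larch, 91% for birch and no change, holding that “more base should change nothing”.

Alder gives 91.3%, larch 91.3% and birch 91.3%, and raising the free base from lowest to highest brings no change, a shift of 0.012 percentage points, while the free base left is 54% of its own charge in alder and 74% in birch.

    electrophile + nucleophile → acid set free + target (k = 0.140 /M/min)
    nucleophile + acid set free ⇌ protonated nucleophile, settled at all times (K = 220 /M)
    acid set free + free base ⇌ salt of the base, settled at all times (K = 32000 /M)
    nucleophile ⇌ dormant form (K = 1.80, k = 0.680 /min)
    target ⇌ isomer of the product (K = 0.430, k = 0.0710 /min)

With an excess of 0.500 M in my count, the apparent constant leaves 2.09% of the electrophile in a neighbour of birch charged with 0.10 M of electrophile, and that flask holds 1.90%.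

(The runs are calculated for substances that don't exist; the scatter is artificial.)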